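## Analysis of the target

The target is (2S)-5,7-dihydroxy-2-[4-hydroxy-3-(3-methylbut-2-en-1-yl)phenyl]-6,8-bis(3-methylbut-2-en-1-yl)chroman-4-one. It is a flavanone in which a fully substituted phloroglucinol ring A is fused to the dihydropyranone ring C, with ring B on C2. C2 is the only stereocentre. It is benzylic, carries O1 and lies β to the C4 ketone, so it can be lost by reversible oxa-Michael opening of ring C under base or by ionisation under acid, the latter helped by the para oxygen of ring B. The three prenyl groups are trisubstituted alkenes; they rule out hydrogenation, electrophilic halogen and peracids, and in strong protic acid they cyclise onto the neighbouring phenols. Ring A carries six substituents, and C-prenylation of a finished 5,7-dihydroxyflavanone would be neither regioselective nor safe for C2, so the C6 and C8 prenyl groups should arrive together with the carbons of ring A. The difficulty is therefore to set C2 with absolute control, never afterwards expose it to conditions that open ring C, and assemble the crowded ring A without ambiguity. The strategy rests on one feature: with ring A removed, the atoms O1, C2, C3, C4, C4a and C8a form a 2-aryl-2,3-dihydropyran-4-one. Its C2 is the former formyl carbon of the ring B aldehyde, and its C4a=C8a enol ether double bond (C8a electrophilic, C4a nucleophilic) is the edge on which ring A can be grown.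

## Retrosynthetic reasoning

**16 to 15.** The ring B phenol is kept as a silyl ether to the end. A free para-phenol would make C2 far easier to ionise or to open through a quinone-methide path, and a fluoride source removes the group without base. Only the O–Si bond is cut.

**15 to 14.** Ring A is opened at C4a–C5. Forward, this is a Claisen-type condensation: the extended enolate of 14 attacks the ester carbon through C4a, the alkoxy group leaves, and tautomerisation aromatises the ring. The cut is placed here because C5 is then an ester carbon at the correct oxidation level. In 14 no enolate carbon can reach a carbonyl through any ring size other than this six-membered one. C8a is already tied up as the ring C enol ether, so the competing aldol folding of an open polyketone cannot occur.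

**14 to 7 and 12.** The C8–C8a bond is cut. Forward, the terminal carbon of silyloxydiene 12 adds to C8a of the activated pyranone 7, giving 13. The conjugate addition leaves C8a one oxidation level too low, so the C4a=C8a double bond must be restored. This is done by palladium-mediated dehydrosilylation of the ring C silyl enol ether that the addition produces anyway.

A halogen at C4a was weighed as the carrier of this oxidation level and dropped for two reasons:
- Electrophilic halogen does not reliably distinguish C4a from the prenyl alkene.
- After a one-flask ring closure the halogen would sit on a quaternary C4a whose only β-hydrogen, at C8a, is neither acidic nor anti, so it could not leave as hydrogen halide.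

The annulation is therefore run as a formal [4+2] in two stages: C8–C8a with re-oxidation (step 8), then C4a–C5 (step 9).

One caution governs everything after 7. O1 of the pyranone is a vinylogous carboxylate, and deprotonation at C3 could expel it and destroy C2. Strong bases are therefore avoided from 7 onward.

**12 to 11, 10, 9, 8 and 2.** The diene is the bis-silyl dienol ether of β-keto ester 10. Its two prenyl groups are placed by γ- and then α-alkylation of 8 with 2, so the regiochemistry of ring A is decided by ordinary acetoacetate chemistry on an acyclic compound.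

**7 to 4 and 5.** This is the key disconnection. C2–C3 and O1–C8a are cut, which opens ring C and removes the stereocentre. Forward, a chiral titanium Lewis acid directs 5 to one face of the formyl group of 4; acid then closes the ring through adduct 6. Ring C and C2 are made in one catalytic operation from an achiral aldehyde. The C2–O1 bond is formed here and is never broken or remade later.

**4 to 3, 1 and 2.** The aldehyde comes from ortho C-prenylation of 1 with 2 and silylation of 3. These are two simple steps, so the risk of the front end sits in the key step.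

## Alternatives that were turned down

**Alternative 1: aryne annulation of ring C.**
- Disconnection: O1–C8a and C4–C4a together.
- Forward key step: CsF releases the aryne from the silyl triflate A2 and the alkoxide from the β-silyloxy ester A3. The oxygen adds to C8a, and the C4a aryl anion acylates itself on the ester to give the tris(methoxymethyl) flavanone A1.
- For: it is convergent, ring A is carried in aromatic form so no oxidation-level adjustment at C8a is needed, and the C5 alkoxy group steers the alkoxide to the distal aryne carbon. On convergence and on the ring A oxidation level it is stronger than the chosen route.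
- Against:
  - A2 is a hexasubstituted benzene that needs a long regiocontrolled synthesis of its own.
  - The free β-alkoxide of A3 can undergo retro-aldol cleavage or elimination before it finds the aryne.
  - The aryl anion can be quenched by the acidic α-hydrogens of the ester instead of closing the ring.
  - The attacked carbon C8a is flanked by the C8 prenyl group.
  - Three acetal groups must finally be removed with acid from A1, beside three prenyl groups and two ortho phenols.
- Comparison: the chosen route gives up convergence at the aromatic stage. In return the stereocentre is formed in the ring-closing step under non-basic conditions, and only one protecting group has to be removed.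

**Alternative 2: biomimetic Claisen folding of an open chain.**
- Disconnection: C4a–C8a of ring A.
- Forward key step: Mg(OMe)2 in methanol enolises the triketo ester A5, and C4a attacks the terminal ester carbon to give the acylphloroglucinol A4. A4 has the (R)-carbinol, so that a later Mitsunobu closure with inversion can form O1–C2.
- For: the ring A chemistry is classical, and the symmetry of the acylphloroglucinol means either ortho phenol gives the same ring C. On the ring A closure it is as strong as the chosen route, which uses the same reaction type.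
- Against:
  - A5 has several enolisable sites and a β-silyloxy ketone, so aldol folding and β-elimination compete with the Claisen mode.
  - The stereocentre must be inverted late at an electron-rich benzylic carbinol, where ionisation and elimination erode the configuration.
- Comparison: the chosen route keeps the Claisen closure but masks C8a as the ring C enol ether, so only one folding mode exists and no substitution at C2 is ever required.

**Alternative 3: enantiotopic C–H insertion.**
- Disconnection: C2–C3.
- Forward key step: Rh2(PTTL)4 of the required handedness converts the diazoketone A7 into a divalent-rhodium carbenoid at C3, which inserts into one benzylic C–H bond to give the tris-silyl flavanone A6.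
- For: on paper it is the shortest path to the whole skeleton, from an achiral precursor, with the stereocentre set late by a catalyst. On step count it is stronger than the chosen route.
- Against:
  - The carbenoid must ignore three prenyl alkenes (cyclopropanation, allylic insertion).
  - It must also ignore the ether oxygen O1, whose attack gives a five-membered oxonium ylide and a 1,2-benzyl shift.
  - The insertion has to form a six-membered ring, with an acceptor-only carbenoid for which enantiocontrol is modest.
- Comparison: the chosen route accepts more steps in exchange for a key step with broad precedent on aromatic aldehydes and no reactive intermediate that conflicts with the alkenes.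

Key step: step 3

Assumption: the (S)-BINOL–titanium catalyst is taken to deliver the diene to the Si face of the aryl aldehyde, as it does for related carbon nucleophiles; should the sense be opposite, (R)-BINOL is used with no other change.

## Route

Step 1
Reactants: 1 4-hydroxybenzaldehyde; 2 prenyl bromide (1-bromo-3-methylbut-2-ene)
Product: 3 4-hydroxy-3-(3-methylbut-2-en-1-yl)benzaldehyde
Conditions: KOH (10% aq.), 2 added slowly, 23 °C; acidify; chromatography
Reagents that add atoms: none
Why: C-alkylation of an ambident phenoxide in water, where hydrogen bonding to the phenoxide oxygen holds back O-alkylation; the para position is blocked and the two ortho positions are equivalent, so only one C-prenyl isomer can form.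

Step 2
Reactants: 3 4-hydroxy-3-(3-methylbut-2-en-1-yl)benzaldehyde
Product: 4 4-[tert-butyl(dimethyl)silyl]oxy-3-(3-methylbut-2-en-1-yl)benzaldehyde
Conditions: TBSCl, imidazole, DMF, 23 °C
Reagents that add atoms: tert-butyldimethylsilyl chloride, CC(C)(C)[Si](C)(C)Cl
Why: Standard silylation of a phenol; the silyl ether removes the acidic proton that would quench the titanium catalyst and is a weaker donor than a free phenol.

Step 3
Reactants: 4 4-[tert-butyl(dimethyl)silyl]oxy-3-(3-methylbut-2-en-1-yl)benzaldehyde; 5 Danishefsky's diene ((E)-1-methoxy-3-(trimethylsilyloxy)buta-1,3-diene)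
Product: 7 (2S)-2-{4-[tert-butyl(dimethyl)silyl]oxy-3-(3-methylbut-2-en-1-yl)phenyl}-2,3-dihydro-4H-pyran-4-one, via silylated aldol adduct 6 (not isolated)
Conditions: (S)-BINOL (20 mol%), Ti(OiPr)4 (10 mol%), 4 Å MS, Et2O, −20 °C; then CF3CO2H (cat.), CH2Cl2, 0 °C
Reagents that add atoms: none
Why: Tetravalent titanium bearing binaphtholate ligands binds the formyl oxygen of 4 and exposes the Si face of the carbonyl carbon. The CH2 terminus of diene 5 adds to that face in a Mukaiyama aldol step (a concerted [4+2] is the limiting alternative), forming C2–C3 and giving 6. Acid then activates the β-methoxy enone of 6, the C2 oxygen adds to the methoxy-bearing carbon and methanol leaves, a 6-endo-trig addition–elimination that forms O1–C8a and closes ring C. The closest known reaction type is the titanium–binaphthol-catalysed hetero-Diels–Alder reaction of aromatic aldehydes with 1-alkoxy-3-silyloxybutadienes. C2 is the only new stereocentre and, since 4 is achiral, it is controlled by the axial chirality of the ligand alone. Regiochemistry is not in question because the diene is polarised, its CH2 terminus being the only nucleophilic carbon and its methoxy-bearing carbon the only one at the aldehyde oxidation level. The step needs high facial selectivity and retention of the C2–O bond during ring closure; the first rests on the catalyst, the second on cold catalytic acid and on the silyl ether of ring B, which holds back benzylic ionisation. The prenyl group is meta to the formyl group and remote from the metal.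

Step 4
Reactants: 8 methyl acetoacetate; 2 prenyl bromide
Product: 9 methyl 7-methyl-3-oxooct-6-enoate
Conditions: NaH, THF, 0 °C; n-BuLi, 0 °C; 2, 0 → 23 °C; aq. HCl
Reagents that add atoms: none
Why: γ-Alkylation of the acetoacetate dianion; the terminal carbanion is the more basic and more nucleophilic site and displaces the primary allylic bromide by SN2.

Step 5
Reactants: 9 methyl 7-methyl-3-oxooct-6-enoate; 2 prenyl bromide
Product: 10 methyl 7-methyl-2-(3-methylbut-2-en-1-yl)-3-oxooct-6-enoate (racemic)
Conditions: K2CO3, acetone, 56 °C
Reagents that add atoms: none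
Why: C-Alkylation of a β-keto ester enolate at the carbon between the two carbonyl groups; one equivalent of bromide limits double alkylation.

Step 6
Reactants: 10 methyl 7-methyl-2-(3-methylbut-2-en-1-yl)-3-oxooct-6-enoate
Product: 11 methyl 7-methyl-2-(3-methylbut-2-en-1-yl)-3-(trimethylsilyloxy)octa-2,6-dienoate
Conditions: TMSCl, Et3N, pentane, 23 °C; filter, concentrate
Reagents that add atoms: chlorotrimethylsilane, C[Si](C)(C)Cl
Why: O-Silylation of the β-keto ester enol, the first half of the usual two-stage preparation of 1,3-bis(silyloxy)dienes.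

Step 7
Reactants: 11 methyl 7-methyl-2-(3-methylbut-2-en-1-yl)-3-(trimethylsilyloxy)octa-2,6-dienoate
Product: 12 1-methoxy-7-methyl-2-(3-methylbut-2-en-1-yl)-1,3-bis(trimethylsilyloxy)octa-1,3,6-triene (mixture of double-bond isomers; used crude)
Conditions: LiN(iPr)2, THF, −78 °C; TMSCl, −78 → 0 °C; pentane, filter, concentrate
Reagents that add atoms: chlorotrimethylsilane, C[Si](C)(C)Cl
Why: The only hydrogens conjugated to the ester through the silyloxy-enoate are at the γ-CH2, so kinetic deprotonation there and O-silylation of the ester dienolate give the diene; its double-bond geometry is of no consequence because every diene carbon ends sp2 in ring A.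

Step 8
Reactants: 7 (2S)-2-{4-[tert-butyl(dimethyl)silyl]oxy-3-(3-methylbut-2-en-1-yl)phenyl}-2,3-dihydro-4H-pyran-4-one; 12 1-methoxy-7-methyl-2-(3-methylbut-2-en-1-yl)-1,3-bis(trimethylsilyloxy)octa-1,3,6-triene
Product: 14 methyl 4-[(2S)-2-{4-[tert-butyl(dimethyl)silyl]oxy-3-(3-methylbut-2-en-1-yl)phenyl}-4-oxo-3,4-dihydro-2H-pyran-6-yl]-7-methyl-2-(3-methylbut-2-en-1-yl)-3-oxooct-6-enoate (mixture of side-chain diastereomers), via bis-silylated conjugate adduct 13 (not isolated)
Conditions: TMSOTf (0.3 equiv), CH2Cl2, −78 → −40 °C; Et3N, pentane, filter, concentrate; Pd(OAc)2 (1.1 equiv), MeCN, 23 °C; aq. NH4Cl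
Reagents that add atoms: none
Why: Catalytic silyl triflate turns the vinylogous ester of 7 into a 4-silyloxy oxocarbenium ion, which the terminal carbon of 12 attacks at C8a (Mukaiyama–Michael addition), leaving ring C as the regiodefined C4–C4a silyl enol ether 13. Divalent palladium then takes up this unhindered enol ether in preference to the tetrasubstituted, ester-conjugated one in the side chain, and β-hydride elimination of the C8a hydrogen restores the C4a=C8a double bond (Saegusa–Ito oxidation). The new centres at C8 and C6 become sp2 in step 9, and C2 is not touched.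

Step 9
Reactants: 14 methyl 4-[(2S)-2-{4-[tert-butyl(dimethyl)silyl]oxy-3-(3-methylbut-2-en-1-yl)phenyl}-4-oxo-3,4-dihydro-2H-pyran-6-yl]-7-methyl-2-(3-methylbut-2-en-1-yl)-3-oxooct-6-enoate
Product: 15 (2S)-2-{4-[tert-butyl(dimethyl)silyl]oxy-3-(3-methylbut-2-en-1-yl)phenyl}-5,7-dihydroxy-6,8-bis(3-methylbut-2-en-1-yl)-2,3-dihydro-4H-chromen-4-one
Conditions: DBU (2 equiv), toluene, 0 → 23 °C; pH 5 acetate buffer
Reagents that add atoms: none
Why: The C8 hydrogen of 14 lies between the C7 ketone and the vinylogous ester, so a mild amidine base forms the extended enolate, whose α-carbon C4a attacks the ester carbonyl in a 6-exo-trig Claisen (Dieckmann-type) condensation; loss of methoxide and tautomerisation give the aromatic ring A. No other ring size is within reach of any enolate carbon, and the base is kept weak, aprotic and cold, with ring B still silylated, to hold back reversible opening of the new flavanone at C2.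

Step 10
Reactants: 15 (2S)-2-{4-[tert-butyl(dimethyl)silyl]oxy-3-(3-methylbut-2-en-1-yl)phenyl}-5,7-dihydroxy-6,8-bis(3-methylbut-2-en-1-yl)-2,3-dihydro-4H-chromen-4-one
Product: 16 (2S)-5,7-dihydroxy-2-[4-hydroxy-3-(3-methylbut-2-en-1-yl)phenyl]-6,8-bis(3-methylbut-2-en-1-yl)-2,3-dihydro-4H-chromen-4-one (target)
Conditions: HF·pyridine, pyridine, THF, 0 °C
Reagents that add atoms: none
Why: Fluoride cleaves the aryl silyl ether in a buffered, weakly acidic medium in which the flavanone does not open at C2 and the prenyl groups do not cyclise onto the neighbouring phenols.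

## Compound list

1 | 4-hydroxybenzaldehyde | O=Cc1ccc(O)cc1 | starting material
2 | prenyl bromide (1-bromo-3-methylbut-2-ene) | CC(C)=CCBr | starting material
3 | 4-hydroxy-3-(3-methylbut-2-en-1-yl)benzaldehyde | CC(C)=CCc1cc(C=O)ccc1O | intermediate
4 | 4-[tert-butyl(dimethyl)silyl]oxy-3-(3-methylbut-2-en-1-yl)benzaldehyde | CC(C)=CCc1cc(C=O)ccc1O[Si](C)(C)C(C)(C)C | intermediate
5 | Danishefsky's diene, (E)-1-methoxy-3-(trimethylsilyloxy)buta-1,3-diene | CO/C=C/C(=C)O[Si](C)(C)C | starting material
6 | (1E,5S)-5-{4-[tert-butyl(dimethyl)silyl]oxy-3-(3-methylbut-2-en-1-yl)phenyl}-1-methoxy-5-(trimethylsilyloxy)pent-1-en-3-one | CC(C)=CCc1cc([C@H](CC(=O)/C=C/OC)O[Si](C)(C)C)ccc1O[Si](C)(C)C(C)(C)C | intermediate (not isolated)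
7 | (2S)-2-{4-[tert-butyl(dimethyl)silyl]oxy-3-(3-methylbut-2-en-1-yl)phenyl}-2,3-dihydro-4H-pyran-4-one | CC(C)=CCc1cc([C@@H]2CC(=O)C=CO2)ccc1O[Si](C)(C)C(C)(C)C | intermediate
8 | methyl acetoacetate | COC(=O)CC(C)=O | starting material
9 | methyl 7-methyl-3-oxooct-6-enoate | COC(=O)CC(=O)CCC=C(C)C | intermediate
10 | methyl 7-methyl-2-(3-methylbut-2-en-1-yl)-3-oxooct-6-enoate (racemic) | COC(=O)C(CC=C(C)C)C(=O)CCC=C(C)C | intermediate
11 | methyl 7-methyl-2-(3-methylbut-2-en-1-yl)-3-(trimethylsilyloxy)octa-2,6-dienoate | COC(=O)C(CC=C(C)C)=C(O[Si](C)(C)C)CCC=C(C)C | intermediate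
12 | 1-methoxy-7-methyl-2-(3-methylbut-2-en-1-yl)-1,3-bis(trimethylsilyloxy)octa-1,3,6-triene | COC(O[Si](C)(C)C)=C(CC=C(C)C)C(O[Si](C)(C)C)=CCC=C(C)C | intermediate
13 | methyl 4-[(2S)-2-{4-[tert-butyl(dimethyl)silyl]oxy-3-(3-methylbut-2-en-1-yl)phenyl}-4-(trimethylsilyloxy)-3,6-dihydro-2H-pyran-6-yl]-7-methyl-2-(3-methylbut-2-en-1-yl)-3-(trimethylsilyloxy)octa-2,6-dienoate | CC(C)=CCc1cc([C@@H]2CC(O[Si](C)(C)C)=CC(C(CC=C(C)C)C(O[Si](C)(C)C)=C(CC=C(C)C)C(=O)OC)O2)ccc1O[Si](C)(C)C(C)(C)C | intermediate (not isolated)
14 | methyl 4-[(2S)-2-{4-[tert-butyl(dimethyl)silyl]oxy-3-(3-methylbut-2-en-1-yl)phenyl}-4-oxo-3,4-dihydro-2H-pyran-6-yl]-7-methyl-2-(3-methylbut-2-en-1-yl)-3-oxooct-6-enoate | CC(C)=CCc1cc([C@@H]2CC(=O)C=C(C(CC=C(C)C)C(=O)C(CC=C(C)C)C(=O)OC)O2)ccc1O[Si](C)(C)C(C)(C)C | intermediate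
15 | (2S)-2-{4-[tert-butyl(dimethyl)silyl]oxy-3-(3-methylbut-2-en-1-yl)phenyl}-5,7-dihydroxy-6,8-bis(3-methylbut-2-en-1-yl)-2,3-dihydro-4H-chromen-4-one | CC(C)=CCc1cc([C@@H]2CC(=O)c3c(O)c(CC=C(C)C)c(O)c(CC=C(C)C)c3O2)ccc1O[Si](C)(C)C(C)(C)C | intermediate
16 | (2S)-5,7-dihydroxy-2-[4-hydroxy-3-(3-methylbut-2-en-1-yl)phenyl]-6,8-bis(3-methylbut-2-en-1-yl)-2,3-dihydro-4H-chromen-4-one | CC(C)=CCc1cc([C@@H]2CC(=O)c3c(O)c(CC=C(C)C)c(O)c(CC=C(C)C)c3O2)ccc1O | target

## Step count and least certain steps

Total: 10 steps. Longest linear sequence: 7 steps (8 → 9 → 10 → 11 → 12 → 14 → 15 → 16; steps 4 to 10). The aldehyde branch (steps 1 to 3) joins at step 8.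

**Step 3 (key step).** What may go wrong:
- Slow turnover of the electron-rich aldehyde on titanium, which lets a less selective background addition lower the facial selectivity.
- Benzylic ionisation of the carbinol during the acid-mediated closure, which erodes the configuration at C2.

Fallback, from 4 back to 7: replace Lewis-acid catalysis by a stoichiometric reagent-controlled addition and build the ring afterwards. Aldehyde 4 is allylated with (−)-B-allyldiisopinocampheylborane (Et2O, −78 °C, ethanolamine work-up), which is expected to take the Si face, giving (1S)-1-{4-[tert-butyl(dimethyl)silyl]oxy-3-(3-methylbut-2-en-1-yl)phenyl}but-3-en-1-ol F1. Silylation with TESCl and imidazole gives its triethylsilyl ether F2. Wacker oxidation of the terminal alkene (PdCl2 cat., Cu(OAc)2, O2, DMA–H2O) leaves the trisubstituted prenyl alkene alone and gives the methyl ketone F3. Kinetic enolisation of the methyl group with LiN(iPr)2 at −78 °C and formylation with ethyl formate gives the β-keto aldehyde F4. Catalytic CF3CO2H in CH2Cl2 removes the triethylsilyl group and closes ring C by the same 6-endo addition–elimination, with loss of water, to 7.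

**Step 8.** What may go wrong:
- Incomplete conjugate addition of the hindered, doubly substituted diene.
- Ionisation of the C2–O1 bond in the silyl-activated pyranone, with loss of configuration.
- Unselective palladation of both silyl enol ethers.

Fallback, from 7 and 12 back to 14: replace the palladium dehydrosilylation by a selenoxide elimination. The conjugate addition is run as before, but the ring C silyl enol ether of 13 is intercepted at −78 °C with N-(phenylselanyl)phthalimide, which attacks enol ethers but not unactivated alkenes, giving methyl 4-[(2S)-2-{4-[tert-butyl(dimethyl)silyl]oxy-3-(3-methylbut-2-en-1-yl)phenyl}-4-oxo-5-(phenylselanyl)tetrahydro-2H-pyran-6-yl]-7-methyl-2-(3-methylbut-2-en-1-yl)-3-oxooct-6-enoate F5. NaIO4 in aqueous THF oxidises selenium to the selenoxide F6, which loses benzeneselenenic acid by thermal syn-elimination with the C8a hydrogen at 0 to 23 °C and gives 14.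

**Step 9.** What may go wrong:
- Reversible opening of the newly formed flavanone at C2 under the base, with erosion of the enantiomeric purity; this is faster if the ring B silyl ether is lost.
- Slow condensation if the β-keto ester is the site that is deprotonated first.

Fallback, from 14 back to 15: a base-free thermal closure. 14 is heated in xylene at about 140 °C with distillative removal of methanol. Thermal loss of methanol from the β-keto ester gives the acylketene F7, whose enol tautomer across C7–C8 is a dienylketene. It closes the C5–C4a bond by 6π-electrocyclisation and tautomerises to 15 without any phenoxide being formed.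

**Step 1.** What may go wrong: competing O-alkylation and double C-alkylation, which lower the throughput of the first intermediate.

Fallback, from 1 back to 3: an aromatic Claisen route. 1 is O-alkylated with 3-chloro-3-methylbut-1-yne (CuCl2 cat., DBU, MeCN, 0 °C) to 4-[(2-methylbut-3-yn-2-yl)oxy]benzaldehyde F8. Semi-hydrogenation (H2, Pd/CaCO3 poisoned with Pb(OAc)2, quinoline) gives 4-[(2-methylbut-3-en-2-yl)oxy]benzaldehyde F9. Heating in N,N-diethylaniline at about 130 °C brings about the [3,3] rearrangement that delivers the allyl terminus to the ortho carbon and gives 3.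

## Further compounds

F1 | step 3 | (1S)-1-{4-[tert-butyl(dimethyl)silyl]oxy-3-(3-methylbut-2-en-1-yl)phenyl}but-3-en-1-ol | CC(C)=CCc1cc([C@@H](O)CC=C)ccc1O[Si](C)(C)C(C)(C)C
F2 | step 3 | tert-butyl(dimethyl){2-(3-methylbut-2-en-1-yl)-4-[(1S)-1-(triethylsilyloxy)but-3-en-1-yl]phenoxy}silane | CC(C)=CCc1cc([C@@H](O[Si](CC)(CC)CC)CC=C)ccc1O[Si](C)(C)C(C)(C)C
F3 | step 3 | (4S)-4-{4-[tert-butyl(dimethyl)silyl]oxy-3-(3-methylbut-2-en-1-yl)phenyl}-4-(triethylsilyloxy)butan-2-one | CC(C)=CCc1cc([C@@H](O[Si](CC)(CC)CC)CC(C)=O)ccc1O[Si](C)(C)C(C)(C)C
F4 | step 3 | (5S)-5-{4-[tert-butyl(dimethyl)silyl]oxy-3-(3-methylbut-2-en-1-yl)phenyl}-3-oxo-5-(triethylsilyloxy)pentanal | CC(C)=CCc1cc([C@@H](O[Si](CC)(CC)CC)CC(=O)CC=O)ccc1O[Si](C)(C)C(C)(C)C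
F5 | step 8 | methyl 4-[(2S)-2-{4-[tert-butyl(dimethyl)silyl]oxy-3-(3-methylbut-2-en-1-yl)phenyl}-4-oxo-5-(phenylselanyl)tetrahydro-2H-pyran-6-yl]-7-methyl-2-(3-methylbut-2-en-1-yl)-3-oxooct-6-enoate | CC(C)=CCc1cc([C@@H]2CC(=O)C([Se]c3ccccc3)C(C(CC=C(C)C)C(=O)C(CC=C(C)C)C(=O)OC)O2)ccc1O[Si](C)(C)C(C)(C)C
F6 | step 8 | selenoxide of F5, methyl 4-[(2S)-2-{4-[tert-butyl(dimethyl)silyl]oxy-3-(3-methylbut-2-en-1-yl)phenyl}-4-oxo-5-(phenylseleninyl)tetrahydro-2H-pyran-6-yl]-7-methyl-2-(3-methylbut-2-en-1-yl)-3-oxooct-6-enoate | CC(C)=CCc1cc([C@@H]2CC(=O)C([Se](=O)c3ccccc3)C(C(CC=C(C)C)C(=O)C(CC=C(C)C)C(=O)OC)O2)ccc1O[Si](C)(C)C(C)(C)C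
F7 | step 9 | acylketene, 4-[(2S)-2-{4-[tert-butyl(dimethyl)silyl]oxy-3-(3-methylbut-2-en-1-yl)phenyl}-4-oxo-3,4-dihydro-2H-pyran-6-yl]-7-methyl-2-(3-methylbut-2-en-1-yl)octa-1,6-diene-1,3-dione | CC(C)=CCc1cc([C@@H]2CC(=O)C=C(C(CC=C(C)C)C(=O)C(CC=C(C)C)=C=O)O2)ccc1O[Si](C)(C)C(C)(C)C
F8 | step 1 | 4-[(2-methylbut-3-yn-2-yl)oxy]benzaldehyde | O=Cc1ccc(OC(C)(C)C#C)cc1
F9 | step 1 | 4-[(2-methylbut-3-en-2-yl)oxy]benzaldehyde | O=Cc1ccc(OC(C)(C)C=C)cc1
A1 | alternative 1 | (2S)-5,7-bis(methoxymethoxy)-2-[4-(methoxymethoxy)-3-(3-methylbut-2-en-1-yl)phenyl]-6,8-bis(3-methylbut-2-en-1-yl)chroman-4-one | CC(C)=CCc1cc([C@@H]2CC(=O)c3c(OCOC)c(CC=C(C)C)c(OCOC)c(CC=C(C)C)c3O2)ccc1OCOC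
A2 | alternative 1 | 3,5-bis(methoxymethoxy)-2,4-bis(3-methylbut-2-en-1-yl)-6-(trimethylsilyl)phenyl trifluoromethanesulfonate | COCOc1c(CC=C(C)C)c(OCOC)c(CC=C(C)C)c(OS(=O)(=O)C(F)(F)F)c1[Si](C)(C)C
A3 | alternative 1 | methyl (3S)-3-[4-(methoxymethoxy)-3-(3-methylbut-2-en-1-yl)phenyl]-3-(trimethylsilyloxy)propanoate | CC(C)=CCc1cc([C@H](CC(=O)OC)O[Si](C)(C)C)ccc1OCOC
A4 | alternative 2 | (3R)-3-[tert-butyl(dimethyl)silyl]oxy-3-[4-(methoxymethoxy)-3-(3-methylbut-2-en-1-yl)phenyl]-1-[2,4,6-trihydroxy-3,5-bis(3-methylbut-2-en-1-yl)phenyl]propan-1-one | CC(C)=CCc1cc([C@H](O[Si](C)(C)C(C)(C)C)CC(=O)c2c(O)c(CC=C(C)C)c(O)c(CC=C(C)C)c2O)ccc1OCOC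
A5 | alternative 2 | methyl (9R)-9-[tert-butyl(dimethyl)silyl]oxy-9-[4-(methoxymethoxy)-3-(3-methylbut-2-en-1-yl)phenyl]-2,4-bis(3-methylbut-2-en-1-yl)-3,5,7-trioxononanoate | CC(C)=CCc1cc([C@H](O[Si](C)(C)C(C)(C)C)CC(=O)CC(=O)C(CC=C(C)C)C(=O)C(CC=C(C)C)C(=O)OC)ccc1OCOC
A6 | alternative 3 | (2S)-5,7-bis{[tert-butyl(dimethyl)silyl]oxy}-2-{4-[tert-butyl(dimethyl)silyl]oxy-3-(3-methylbut-2-en-1-yl)phenyl}-6,8-bis(3-methylbut-2-en-1-yl)chroman-4-one | CC(C)=CCc1cc([C@@H]2CC(=O)c3c(O[Si](C)(C)C(C)(C)C)c(CC=C(C)C)c(O[Si](C)(C)C(C)(C)C)c(CC=C(C)C)c3O2)ccc1O[Si](C)(C)C(C)(C)C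
A7 | alternative 3 | 1-[2-({4-[tert-butyl(dimethyl)silyl]oxy-3-(3-methylbut-2-en-1-yl)phenyl}methoxy)-4,6-bis{[tert-butyl(dimethyl)silyl]oxy}-3,5-bis(3-methylbut-2-en-1-yl)phenyl]-2-diazoethan-1-one | CC(C)=CCc1cc(COc2c(CC=C(C)C)c(O[Si](C)(C)C(C)(C)C)c(CC=C(C)C)c(O[Si](C)(C)C(C)(C)C)c2C(=O)C=[N+]=[N-])ccc1O[Si](C)(C)C(C)(C)C
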